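The runs are calculated with constants of no real substance.

**Small charge.** A small charge of free catalyst, 78 µM, faces 0.10 M of starting material, far less than the starting material, so each catalyst must turn over about 1282 times to finish the job. The flasks are therefore best counted in turnovers.

all flasks: starting material 0.10 M (in portions, 3); free catalyst 78 µM
- Saturday's: second substrate 0.050 M; run made earlier; portions every 5.0 min
- Wednesday's: second substrate 0.075 M; run made earlier; portions every 5.0 min
- violet: second substrate 0.100 M; the portions of starting material follow each other after 5.0 min, the first at the start; time 50 min
- amber: second substrate 0.100 M; the portions of starting material follow each other after 5.0 min, the first at the start; time 110 min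
- green: second substrate 0.100 M; the portions of starting material follow each other after 5.0 min, the first at the start; time 75 min

| run | time / min | target / % | starting material / % | catalyst intermediate A / % |
|---|---|---|---|---|
| Saturday's | 4.00 | 3 | 30 | 0 |
| Saturday's | 10.0 | 8 | 62 | 0 |
| Saturday's | 20.0 | 14 | 85 | 2 |
| Saturday's | 30.0 | 22 | 77 | 0 |
| Wednesday's | 2.50 | 2 | 31 | 1 |
| Wednesday's | 6.00 | 2 | 64 | 1 |
| Wednesday's | 12.0 | 7 | 94 | 0 |
| Wednesday's | 30.0 | 19 | 79 | 1 |

(standard deviation of a reading: 1.5 percentage points)

- which of these there is most of at the end, counted by the starting material in it, violet (starting material / target / catalyst intermediate A)
- which of these there is most of at the end, counted by the starting material in it, amber (starting material / target / catalyst intermediate A)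
- which of these there is most of at the end, counted by the starting material in it, green (starting material / target / catalyst intermediate A)
- the largest of these amounts at the end, in percent of the starting material charged, violet
- the largest of these amounts at the end, in percent of the starting material charged, amber
- the largest of these amounts at the end, in percent of the starting material charged, green

- the numbers in the tables scatter with a standard deviation of 1.5 percentage points
- a reading or a percentage of target counts all its forms, free or not
- a reading at the moment of an addition is taken just before it

**Counting turnovers.** Let N be the turnover frequency: target formed, divided by catalyst charged and by the time since the start. Saturday's run read 22 % target at 30.0 min, or 282 turnovers, so N there is 9.40 min⁻¹. Wednesday's run read 19 % at 30.0 min, so N there is 8.12 min⁻¹, lower than Saturday's.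

**First estimate.** Taking the mean of the two as a constant N, amber reaches 75.2 % target at 110 min.

**Weak link.** That mean treats second substrate as idle, yet N fell as second substrate rose. The gap is 3 percentage points between readings that each scatter by 1.5 points, so it is uncertain, but it is the best evidence at hand. My reckoning therefore lets the reciprocal of N rise by equal steps, as if second substrate kept catalyst away from target. Violet's charge of 0.100 M lies one more equal step beyond Wednesday's, which gives N = 7.15 min⁻¹. Catalyst holds a negligible share of the charge, so starting material is the remainder. Violet then ends with 72.1 % starting material, green with 58.2 % starting material, and amber with 61.3 % target.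

**The forecast.** The forecast judged second substrate “so it is zero order there too, perhaps slightly inhibiting”. It gave 66 % starting material for violet, 73 % target for amber and 51 % starting material for green, so it stands above my amber figure and below my green one.

**The result.** Violet ends with 70.9 % starting material, amber with 59.0 % target and green with 57.3 % starting material.

    free catalyst + target ⇌ idle complex, settled at all times (K = 3.80 M⁻¹)
    starting material + free catalyst ⇌ catalyst intermediate A (K = 13.0 M⁻¹, k = 190 M⁻¹ s⁻¹)
    second substrate + free catalyst ⇌ catalyst intermediate B (K = 150 M⁻¹, k = 4.20 M⁻¹ s⁻¹)
    catalyst intermediate B → free catalyst + second product (k = 0.260 s⁻¹)
    catalyst intermediate A → free catalyst + target (k = 0.430 s⁻¹)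

**Longer time.** Amber's N comes to 6.88 min⁻¹, close to the 7.15 min⁻¹ carried forward. Amber and violet share one recipe, and amber's starting material stands at 41.0 % against violet's 70.9 % because amber runs for 110 min and violet for 50 min. The neighbour of violet with 1.9 × 10⁻⁴ M of free catalyst, counted at the same N, comes to 67.9 % target at 50 min, and that flask holds 61.9 % target.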